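**Strategy.** The fused resorcinol ring of the indane (C3a, C4, C5–O, C6, C7–O, C7a) is built last among the core rings: its two meta oxygens are read as a ketene carbonyl (C7) and an ynol ether (C5). A cyclopentenyl diazomethyl ketone that already carries the trans C1/C2 aryl pair and a silylated C3 oxygen is photolysed with ethoxyacetylene; Wolff rearrangement, [2+2] addition, 4π opening and 6π closure form C3a–C4, C4–C5, C6–C7 and C7–C7a and the arene in one operation. The C3 oxygen then becomes the sulfone for a Ramberg–Bäcklund union with an enantiopure dihydrobenzofuran fragment.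

Key step: step 8

**Remarks on the chemistry**
- Indane locants follow the target throughout: C1 carries the 4-oxygenated phenyl group, C2 the 3,5-dioxygenated phenyl group, C3 the oxygen, sulfur or alkylidene group, and C7 the oxygen next to C7a.
- Assumption: (R)-BINAP is taken to give the (3R) centre in step 1 by analogy with the parent phenyl addition to cyclopentenone, and Rh2(R-PTAD)4 (PTAD = (1-adamantyl)(phthalimido)acetate) is taken to give the (3R) centre in step 15. If either sense of induction proves opposite, the antipodal ligand is used and nothing else changes.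
- The diazo ketone is made by diazo transfer to a methyl ketone, because diazomethane adds as a 1,3-dipole to conjugated acid chlorides.
- The positions of the acyl group and of the oxygen on the five-membered ring are fixed by enolate chemistry (steps 1, 2 and 5), so no regiochemical choice between two ketone α-positions is needed.
- The benzylic C3 alcohol itself is the handle for sulfur; no indanone is required.

**Route**

Step 1
Reactants: 1 cyclopent-2-en-1-one; 2 1-bromo-3,5-dimethoxybenzene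
Product: 6 {[(3R)-3-(3,5-dimethoxyphenyl)cyclopent-1-en-1-yl]oxy}trimethylsilane, via (3,5-dimethoxyphenyl)lithium 3 (not isolated), via (3,5-dimethoxyphenyl)titanium triisopropoxide 4 (not isolated), via titanium enolate 5 (not isolated)
Conditions: 2, n-BuLi, THF, −78 °C; ClTi(OiPr)3, −78 → 20 °C; then 1, [Rh(OH)(cod)]2 (1.5 mol%), (R)-BINAP (3.3 mol%), THF, 20 °C; then LiOiPr, Me3SiCl, 20 °C
Reagents that add atoms: chlorotrimethylsilane, C[Si](C)(C)Cl
Why: Rhodium-catalysed asymmetric 1,4-addition (Hayashi–Miyaura type, aryltitanium variant) transfers the aryl group to C3 of 1 under control of (R)-BINAP, which should set the (R) centre, and silylation of the titanium enolate fixes the enol double bond on the side of the new stereocentre.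

Step 2
Reactants: 6 {[(3R)-3-(3,5-dimethoxyphenyl)cyclopent-1-en-1-yl]oxy}trimethylsilane
Product: 9 (2S,3S)-3-(3,5-dimethoxyphenyl)-2-hydroxycyclopentan-1-one (2,3-trans), via silyloxy epoxide 7 (not isolated), via 2-trimethylsilyloxy ketone 8 (not isolated)
Conditions: mCPBA, NaHCO3, CH2Cl2, −20 → 0 °C; then HCl (1 M aq), THF, 0 °C
Reagents that add atoms: 3-chloroperbenzoic acid, OOC(=O)c1cccc(Cl)c1
Why: Rubottom oxidation, in which the peracid epoxidises the electron-rich enol ether on the face opposite the C3 aryl group and silyl migration followed by hydrolysis leaves the C2 hydroxyl trans to the aryl group (a centre of no later consequence).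

Step 3
Reactants: 9 (2S,3S)-3-(3,5-dimethoxyphenyl)-2-hydroxycyclopentan-1-one
Product: 10 (2S,3S)-2-[(tert-butyldimethylsilyl)oxy]-3-(3,5-dimethoxyphenyl)cyclopentan-1-one
Conditions: t-BuMe2SiCl, imidazole, DMF, 20 °C
Reagents that add atoms: tert-butyldimethylsilyl chloride, CC(C)(C)[Si](C)(C)Cl
Why: Standard silylation of a secondary alcohol masks the oxygen that becomes the indane C3 oxygen, prevents ketol isomerisation and makes the C2 proton kinetically inert in the next step.

Step 4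
Reactants: 10 (2S,3S)-2-[(tert-butyldimethylsilyl)oxy]-3-(3,5-dimethoxyphenyl)cyclopentan-1-one
Product: 12 (4S,5S)-5-[(tert-butyldimethylsilyl)oxy]-4-(3,5-dimethoxyphenyl)cyclopent-2-en-1-one, via trimethylsilyl enol ether 11 (not isolated)
Conditions: LiN(iPr)2, THF, −78 °C; Me3SiCl; then Pd(OAc)2, MeCN, 20 °C
Reagents that add atoms: none
Why: Saegusa–Ito dehydrogenation, in which the amide base removes a proton from the unhindered C5 methylene and not from the silyloxy-bearing C2, and divalent palladium converts the enol silane into the enone under base-free conditions that leave the now γ-benzylic C4 centre untouched.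

Step 5
Reactants: 12 (4S,5S)-5-[(tert-butyldimethylsilyl)oxy]-4-(3,5-dimethoxyphenyl)cyclopent-2-en-1-one; 13 (4-methoxyphenyl)magnesium bromide
Product: 16 (3R,4S,5S)-5-[(tert-butyldimethylsilyl)oxy]-4-(3,5-dimethoxyphenyl)-3-(4-methoxyphenyl)cyclopent-1-en-1-yl trifluoromethanesulfonate (all-trans), via bromomagnesium diarylcuprate 14 (not isolated), via bromomagnesium enolate 15 (not isolated)
Conditions: 13 (2.2 equiv), CuBr·SMe2 (1.1 equiv), THF, −78 → −30 °C; then N-(5-chloropyridin-2-yl)bis(trifluoromethanesulfonimide), −78 → 0 °C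
Reagents that add atoms: N-(5-chloropyridin-2-yl)bis(trifluoromethanesulfonimide), FC(F)(F)S(=O)(=O)N(c1ccc(Cl)cn1)S(=O)(=O)C(F)(F)F
Why: Cuprate conjugate addition to a 4-substituted cyclopentenone occurs anti to the C4 aryl group and so sets the trans diaryl relationship, and O-sulfonylation of the regiodefined enolate (conjugate addition–enolate triflation) places the triflate on the carbon that must carry the acyl group.

Step 6
Reactants: 16 (3R,4S,5S)-5-[(tert-butyldimethylsilyl)oxy]-4-(3,5-dimethoxyphenyl)-3-(4-methoxyphenyl)cyclopent-1-en-1-yl trifluoromethanesulfonate; 17 tributyl(1-ethoxyvinyl)stannane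
Product: 19 1-[(3S,4S,5S)-5-[(tert-butyldimethylsilyl)oxy]-4-(3,5-dimethoxyphenyl)-3-(4-methoxyphenyl)cyclopent-1-en-1-yl]ethan-1-one, via 1-ethoxyvinyl diene 18 (not isolated)
Conditions: 17, Pd(PPh3)4 (5 mol%), LiCl, THF, 65 °C; then HCl (1 M aq), THF, 0 °C
Reagents that add atoms: water, O
Why: Stille coupling of an enol triflate with an α-ethoxyvinylstannane followed by mild hydrolysis of the dienyl ether is a standard way to an α,β-unsaturated methyl ketone and leaves the silyl ether and the stereocentres intact.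

Step 7
Reactants: 19 1-[(3S,4S,5S)-5-[(tert-butyldimethylsilyl)oxy]-4-(3,5-dimethoxyphenyl)-3-(4-methoxyphenyl)cyclopent-1-en-1-yl]ethan-1-one
Product: 21 2-diazo-1-[(3S,4S,5S)-5-[(tert-butyldimethylsilyl)oxy]-4-(3,5-dimethoxyphenyl)-3-(4-methoxyphenyl)cyclopent-1-en-1-yl]ethan-1-one, via trifluoroacetyl diketone 20 (not isolated)
Conditions: LiN(SiMe3)2, THF, −78 °C; CF3CO2CH2CF3; then MsN3, Et3N, H2O, MeCN, 20 °C
Reagents that add atoms: methanesulfonyl azide, CS(=O)(=O)N=[N+]=[N-]
Why: Detrifluoroacetylative diazo transfer, in which kinetic deprotonation of the methyl group, trifluoroacetylation and reaction with the sulfonyl azide give the α,β-unsaturated diazomethyl ketone without exposing a conjugated acid chloride to diazomethane.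

Step 8
Reactants: 21 2-diazo-1-[(3S,4S,5S)-5-[(tert-butyldimethylsilyl)oxy]-4-(3,5-dimethoxyphenyl)-3-(4-methoxyphenyl)cyclopent-1-en-1-yl]ethan-1-one; 22 ethoxyacetylene
Product: 27 (1S,2S,3S)-3-[(tert-butyldimethylsilyl)oxy]-2-(3,5-dimethoxyphenyl)-5-ethoxy-1-(4-methoxyphenyl)indan-7-ol, via vinylketene 23 (not isolated), via 4-vinylcyclobutenone 24 (not isolated), via dienylketene 25 (not isolated), via cyclohexadienone 26 (not isolated)
Conditions: 22 (3 equiv), ClCH2CH2Cl, hν (medium-pressure Hg lamp, Pyrex), 20 °C; then 80 °C, sealed tube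
Reagents that add atoms: none
Why: Irradiation expels N2 and the cyclopentenyl group migrates (Wolff rearrangement) to give vinylketene 23, whose carbonyl carbon is attacked by the nucleophilic terminal carbon of 22 in a regiospecific [2+2] cycloaddition to cyclobutenone 24; heat opens 24 by 4π electrocyclisation to dienylketene 25, which closes by 6π electrocyclisation onto the ring alkene carbon (future C7a) and tautomerises from dienone 26 to phenol 27. The closest known reaction type is the photochemical Wolff variant of the Danheiser benzannulation of α,β-unsaturated diazo ketones with alkoxyalkynes. The transient four-membered ring closes by [2+2] cycloaddition and the new six-membered arene ring by thermal 6π electrocyclisation of the Z-dienylketene, the reversible 4π opening funnelling material to the geometry that can cyclise. No stereocentre is created; C1 and C2 (C3 and C4 of 21) should be carried through because no step ionises or deprotonates the allylic C1–H. The selectivity needed is regiochemical (C7–OH next to C7a, C5–OEt meta to it) and is secured by the ketene and ynol ether polarity, while the silyl ether blocks lactonisation of the ketene by the C3 oxygen.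

Step 9
Reactants: 27 (1S,2S,3S)-3-[(tert-butyldimethylsilyl)oxy]-2-(3,5-dimethoxyphenyl)-5-ethoxy-1-(4-methoxyphenyl)indan-7-ol
Product: 28 tert-butyl{[(1S,2S,3S)-2-(3,5-dimethoxyphenyl)-5-ethoxy-7-methoxy-1-(4-methoxyphenyl)indan-3-yl]oxy}dimethylsilane
Conditions: MeI, K2CO3, acetone, 50 °C
Reagents that add atoms: iodomethane, CI
Why: Williamson methylation of the phenol puts C7–O in the same ether form as the other phenols, so that thiolate alkylation, oxidation and the basic olefination later meet no free phenoxide.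

Step 10
Reactants: 28 tert-butyl{[(1S,2S,3S)-2-(3,5-dimethoxyphenyl)-5-ethoxy-7-methoxy-1-(4-methoxyphenyl)indan-3-yl]oxy}dimethylsilane
Product: 29 (1S,2S,3S)-2-(3,5-dimethoxyphenyl)-5-ethoxy-7-methoxy-1-(4-methoxyphenyl)indan-3-ol
Conditions: Bu4NF, THF, 20 → 40 °C
Reagents that add atoms: none
Why: Fluoride-mediated cleavage of the silyl ether frees the benzylic C3 alcohol without touching aryl ethers or stereocentres.

Step 11
Reactants: 29 (1S,2S,3S)-2-(3,5-dimethoxyphenyl)-5-ethoxy-7-methoxy-1-(4-methoxyphenyl)indan-3-ol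
Product: 30 S-[(1S,2S,3S)-2-(3,5-dimethoxyphenyl)-5-ethoxy-7-methoxy-1-(4-methoxyphenyl)indan-3-yl] ethanethioate
Conditions: AcSH, ZnI2 (0.5 equiv), ClCH2CH2Cl, 20 °C
Reagents that add atoms: thioacetic acid, CC(=O)S
Why: ZnI2-promoted substitution of a benzylic alcohol by thioacetic acid proceeds through the secondary indanyl cation (SN1), which should be captured on the face opposite the C2 aryl group; the C3 configuration is erased in step 21, so either epimer serves.

Step 12
Reactants: 31 5-bromo-2-hydroxybenzonitrile; 32 4-methoxybenzyl chloride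
Product: 33 5-bromo-2-[(4-methoxybenzyl)oxy]benzonitrile
Conditions: K2CO3, DMF, 60 °C
Reagents that add atoms: none
Why: Williamson etherification of the acidic cyanophenol installs the 4-methoxybenzyl group whose methylene carbon becomes C2 of the dihydrobenzofuran.

Step 13
Reactants: 33 5-bromo-2-[(4-methoxybenzyl)oxy]benzonitrile; 34 (3,5-dimethoxyphenyl)magnesium chloride
Product: 36 {5-bromo-2-[(4-methoxybenzyl)oxy]phenyl}(3,5-dimethoxyphenyl)methanone, via chloromagnesium ketimine 35 (not isolated)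
Conditions: 34, THF, 0 → 65 °C; then HCl (1 M aq), 20 °C
Reagents that add atoms: water, O
Why: Addition of an aryl Grignard reagent to the nitrile stops at the ketimine salt, whose hydrolysis gives the diaryl ketone while the aryl bromide and the benzyl ether stay inert.

Step 14
Reactants: 36 {5-bromo-2-[(4-methoxybenzyl)oxy]phenyl}(3,5-dimethoxyphenyl)methanone
Product: 37 hydrazone of 36
Conditions: N2H4·H2O, AcOH (cat.), EtOH, 80 °C
Reagents that add atoms: hydrazine, NN
Why: Condensation of the diaryl ketone with hydrazine gives the N-unsubstituted hydrazone needed for oxidation to a diaryldiazomethane.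

Step 15
Reactants: 37 hydrazone of 36
Product: 39 (2S,3R)-5-bromo-3-(3,5-dimethoxyphenyl)-2-(4-methoxyphenyl)-2,3-dihydro-1-benzofuran (cis), via diaryldiazomethane 38 (not isolated)
Conditions: MnO2, CH2Cl2, 0 °C; then Rh2(R-PTAD)4 (1 mol%), CH2Cl2, −20 → 0 °C
Reagents that add atoms: none
Why: Oxidation to the diaryldiazomethane and dirhodium-catalysed intramolecular 1,5 C–H insertion of the donor/donor carbene into the activated benzylic ether C–H bond is an established enantioselective route to cis-2,3-diaryl-2,3-dihydrobenzofurans, in which the chiral carboxylate ligands set C3 and the concerted insertion gives the cis C2 centre.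

Step 16
Reactants: 39 (2S,3R)-5-bromo-3-(3,5-dimethoxyphenyl)-2-(4-methoxyphenyl)-2,3-dihydro-1-benzofuran
Product: 40 (2R,3R)-5-bromo-3-(3,5-dimethoxyphenyl)-2-(4-methoxyphenyl)-2,3-dihydro-1-benzofuran (trans)
Conditions: BF3·OEt2 (0.2 equiv), CH2Cl2 (dilute), −20 → 0 °C
Reagents that add atoms: none
Why: Lewis-acid-catalysed epimerisation, in which reversible heterolysis of the C2–O bond gives a 4-methoxybenzylic cation that recloses on the phenol oxygen to the more stable trans five-membered ring while C3, which is not involved, keeps its configuration.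

Step 17
Reactants: 40 (2R,3R)-5-bromo-3-(3,5-dimethoxyphenyl)-2-(4-methoxyphenyl)-2,3-dihydro-1-benzofuran
Product: 43 [(2R,3R)-3-(3,5-dimethoxyphenyl)-2-(4-methoxyphenyl)-2,3-dihydro-1-benzofuran-5-yl]methanol, via aryllithium 41 (not isolated), via 5-carbaldehyde 42 (not isolated)
Conditions: n-BuLi, THF, −78 °C; DMF, −78 → 0 °C; then MeOH, NaBH4, 0 °C
Reagents that add atoms: N,N-dimethylformamide, CN(C)C=O
Why: Bromine–lithium exchange, formylation and borohydride reduction in one flask is a standard one-carbon homologation of an aryl bromide to a benzylic alcohol, the exchange being faster than deprotonation of the benzylic ring positions at −78 °C.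

Step 18
Reactants: 43 [(2R,3R)-3-(3,5-dimethoxyphenyl)-2-(4-methoxyphenyl)-2,3-dihydro-1-benzofuran-5-yl]methanol
Product: 44 (2R,3R)-5-(bromomethyl)-3-(3,5-dimethoxyphenyl)-2-(4-methoxyphenyl)-2,3-dihydro-1-benzofuran
Conditions: PPh3, CBr4, CH2Cl2, 0 °C (used at once)
Reagents that add atoms: tetrabromomethane, BrC(Br)(Br)Br
Why: Appel bromination converts the electron-rich benzylic alcohol into the bromide under neutral conditions that do not ionise the acid-sensitive dihydrofuran.

Step 19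
Reactants: 30 S-[(1S,2S,3S)-2-(3,5-dimethoxyphenyl)-5-ethoxy-7-methoxy-1-(4-methoxyphenyl)indan-3-yl] ethanethioate; 44 (2R,3R)-5-(bromomethyl)-3-(3,5-dimethoxyphenyl)-2-(4-methoxyphenyl)-2,3-dihydro-1-benzofuran
Product: 46 (2R,3R)-3-(3,5-dimethoxyphenyl)-5-({[(1S,2S,3S)-2-(3,5-dimethoxyphenyl)-5-ethoxy-7-methoxy-1-(4-methoxyphenyl)indan-3-yl]sulfanyl}methyl)-2-(4-methoxyphenyl)-2,3-dihydro-1-benzofuran, via sodium indane-3-thiolate 45 (not isolated)
Conditions: 30, NaOMe, MeOH/THF (degassed), 0 °C; then 44, THF, 0 → 20 °C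
Reagents that add atoms: none
Why: Methanolysis of the thioester liberates the thiolate, which is alkylated at once by the reactive benzylic bromide (SN2 thioether synthesis), joining the two halves without acid.

Step 20
Reactants: 46 (2R,3R)-3-(3,5-dimethoxyphenyl)-5-({[(1S,2S,3S)-2-(3,5-dimethoxyphenyl)-5-ethoxy-7-methoxy-1-(4-methoxyphenyl)indan-3-yl]sulfanyl}methyl)-2-(4-methoxyphenyl)-2,3-dihydro-1-benzofuran
Product: 48 (2R,3R)-3-(3,5-dimethoxyphenyl)-5-({[(1S,2S,3S)-2-(3,5-dimethoxyphenyl)-5-ethoxy-7-methoxy-1-(4-methoxyphenyl)indan-3-yl]sulfonyl}methyl)-2-(4-methoxyphenyl)-2,3-dihydro-1-benzofuran, via sulfoxide 47 (not isolated)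
Conditions: mCPBA (2.2 equiv), NaHCO3, CH2Cl2, 0 °C
Reagents that add atoms: 3-chloroperbenzoic acid, OOC(=O)c1cccc(Cl)c1
Why: Peracid oxidation of a dialkyl sulfide to the sulfone through the sulfoxide is fast compared with any oxidation of the aryl ethers.

Step 21
Reactants: 48 (2R,3R)-3-(3,5-dimethoxyphenyl)-5-({[(1S,2S,3S)-2-(3,5-dimethoxyphenyl)-5-ethoxy-7-methoxy-1-(4-methoxyphenyl)indan-3-yl]sulfonyl}methyl)-2-(4-methoxyphenyl)-2,3-dihydro-1-benzofuran
Product: 51 (2R,3R)-3-(3,5-dimethoxyphenyl)-5-{(E)-[(1S,2S)-2-(3,5-dimethoxyphenyl)-5-ethoxy-7-methoxy-1-(4-methoxyphenyl)indan-3-ylidene]methyl}-2-(4-methoxyphenyl)-2,3-dihydro-1-benzofuran, via α-chloro sulfone 49 (not isolated), via episulfone 50 (not isolated)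
Conditions: KOH (powdered), CCl4, t-BuOH, H2O, 60 °C
Reagents that add atoms: none
Why: Ramberg–Bäcklund reaction (KOH/CCl4 variant), in which α-chlorination, 1,3-elimination to the episulfone and loss of SO2 give the exocyclic trisubstituted alkene, a transformation known for 3-(benzylsulfonyl)-1,2-diarylindanes; the E isomer is expected because the intermediates epimerise under base and the aryl group avoids the peri C4–H.

Step 22
Reactants: 51 (2R,3R)-3-(3,5-dimethoxyphenyl)-5-{(E)-[(1S,2S)-2-(3,5-dimethoxyphenyl)-5-ethoxy-7-methoxy-1-(4-methoxyphenyl)indan-3-ylidene]methyl}-2-(4-methoxyphenyl)-2,3-dihydro-1-benzofuran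
Product: 53 (1S,2S,3E)-2-(3,5-dihydroxyphenyl)-3-{[(2R,3R)-3-(3,5-dihydroxyphenyl)-2-(4-hydroxyphenyl)-2,3-dihydro-1-benzofuran-5-yl]methylidene}-1-(4-hydroxyphenyl)indane-5,7-diol (CNP0184753.1), via octakis(dibromoboryl) ether 52 (not isolated)
Conditions: BBr3 (excess), CH2Cl2, −78 → 20 °C; then H2O, 0 °C
Reagents that add atoms: none
Why: Lewis-acid cleavage of the seven aryl methyl ethers and the aryl ethyl ether with BBr3, followed by hydrolysis of the aryl borates, frees all eight phenols; should the dihydrofuran C2–O bond open transiently, reclosure gives the same trans isomer because C3 is unaffected.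

**Compound list**

1 | cyclopent-2-en-1-one | O=C1C=CCC1 | starting material
2 | 1-bromo-3,5-dimethoxybenzene | COc1cc(Br)cc(OC)c1 | starting material
3 | (3,5-dimethoxyphenyl)lithium | COc1cc([Li])cc(OC)c1 | intermediate (not isolated)
4 | (3,5-dimethoxyphenyl)titanium triisopropoxide | COc1cc(cc(OC)c1)[Ti](OC(C)C)(OC(C)C)OC(C)C | intermediate (not isolated)
5 | triisopropoxytitanium enolate of (3R)-3-(3,5-dimethoxyphenyl)cyclopentanone, enolised towards C2 | CC(C)O[Ti](OC(C)C)(OC(C)C)OC1=C[C@H](c2cc(OC)cc(OC)c2)CC1 | intermediate (not isolated)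
6 | {[(3R)-3-(3,5-dimethoxyphenyl)cyclopent-1-en-1-yl]oxy}trimethylsilane | C[Si](C)(C)OC1=C[C@H](c2cc(OC)cc(OC)c2)CC1 | intermediate
7 | 4-(3,5-dimethoxyphenyl)-1-(trimethylsilyloxy)-6-oxabicyclo[3.1.0]hexane, epoxide oxygen anti to the aryl group, aryl-bearing carbon as in 6 | C[Si](C)(C)O[C@@]12CC[C@@H](c3cc(OC)cc(OC)c3)[C@@H]1O2 | intermediate (not isolated)
8 | (2S,3S)-3-(3,5-dimethoxyphenyl)-2-(trimethylsilyloxy)cyclopentan-1-one | C1CC(=O)[C@@H](O[Si](C)(C)C)[C@@H]1c2cc(OC)cc(OC)c2 | intermediate (not isolated)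
9 | (2S,3S)-3-(3,5-dimethoxyphenyl)-2-hydroxycyclopentan-1-one (trans) | C1CC(=O)[C@@H](O)[C@@H]1c2cc(OC)cc(OC)c2 | intermediate
10 | (2S,3S)-2-[(tert-butyldimethylsilyl)oxy]-3-(3,5-dimethoxyphenyl)cyclopentan-1-one | C1CC(=O)[C@@H](O[Si](C)(C)C(C)(C)C)[C@@H]1c2cc(OC)cc(OC)c2 | intermediate
11 | trimethylsilyl enol ether of 10 formed towards C5, stereocentres as in 10 | C1C=C(O[Si](C)(C)C)[C@@H](O[Si](C)(C)C(C)(C)C)[C@@H]1c2cc(OC)cc(OC)c2 | intermediate (not isolated)
12 | (4S,5S)-5-[(tert-butyldimethylsilyl)oxy]-4-(3,5-dimethoxyphenyl)cyclopent-2-en-1-one | C1=CC(=O)[C@@H](O[Si](C)(C)C(C)(C)C)[C@@H]1c2cc(OC)cc(OC)c2 | intermediate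
13 | (4-methoxyphenyl)magnesium bromide | COc1ccc([Mg]Br)cc1 | starting material
14 | bromomagnesium bis(4-methoxyphenyl)cuprate | COc1ccc(cc1)[Cu-]c1ccc(OC)cc1.[Mg+]Br | intermediate (not isolated)
15 | bromomagnesium (3R,4S,5S)-5-[(tert-butyldimethylsilyl)oxy]-4-(3,5-dimethoxyphenyl)-3-(4-methoxyphenyl)cyclopent-1-en-1-olate | COc1ccc([C@H]2C=C(O[Mg]Br)[C@@H](O[Si](C)(C)C(C)(C)C)[C@@H]2c2cc(OC)cc(OC)c2)cc1 | intermediate (not isolated)
16 | (3R,4S,5S)-5-[(tert-butyldimethylsilyl)oxy]-4-(3,5-dimethoxyphenyl)-3-(4-methoxyphenyl)cyclopent-1-en-1-yl trifluoromethanesulfonate (all-trans) | COc1ccc([C@H]2C=C(OS(=O)(=O)C(F)(F)F)[C@@H](O[Si](C)(C)C(C)(C)C)[C@@H]2c2cc(OC)cc(OC)c2)cc1 | intermediate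
17 | tributyl(1-ethoxyvinyl)stannane | CCCC[Sn](CCCC)(CCCC)C(=C)OCC | starting material
18 | 1-ethoxyvinyl diene: 16 with the triflate replaced by a 1-ethoxyvinyl group, stereocentres as in 16 | COc1ccc([C@H]2C=C(C(=C)OCC)[C@@H](O[Si](C)(C)C(C)(C)C)[C@@H]2c2cc(OC)cc(OC)c2)cc1 | intermediate (not isolated)
19 | 1-[(3S,4S,5S)-5-[(tert-butyldimethylsilyl)oxy]-4-(3,5-dimethoxyphenyl)-3-(4-methoxyphenyl)cyclopent-1-en-1-yl]ethan-1-one | COc1ccc([C@H]2C=C(C(C)=O)[C@@H](O[Si](C)(C)C(C)(C)C)[C@@H]2c2cc(OC)cc(OC)c2)cc1 | intermediate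
20 | 4,4,4-trifluoro-1-(cyclopentenyl)butane-1,3-dione derived from 19, stereocentres as in 19 | COc1ccc([C@H]2C=C(C(=O)CC(=O)C(F)(F)F)[C@@H](O[Si](C)(C)C(C)(C)C)[C@@H]2c2cc(OC)cc(OC)c2)cc1 | intermediate (not isolated)
21 | 2-diazo-1-[(3S,4S,5S)-5-[(tert-butyldimethylsilyl)oxy]-4-(3,5-dimethoxyphenyl)-3-(4-methoxyphenyl)cyclopent-1-en-1-yl]ethan-1-one | COc1ccc([C@H]2C=C(C(=O)C=[N+]=[N-])[C@@H](O[Si](C)(C)C(C)(C)C)[C@@H]2c2cc(OC)cc(OC)c2)cc1 | intermediate (key-step precursor)
22 | ethoxyacetylene | C#COCC | starting material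
23 | vinylketene: 2-(cyclopentenyl)ethen-1-one from 21, stereocentres as in 21 | COc1ccc([C@H]2C=C(C=C=O)[C@@H](O[Si](C)(C)C(C)(C)C)[C@@H]2c2cc(OC)cc(OC)c2)cc1 | intermediate (not isolated)
24 | 4-(cyclopentenyl)-3-ethoxycyclobut-2-en-1-one, ring stereocentres as in 21, cyclobutenone C4 unassigned | COc1ccc([C@H]2C=C(C3C(=O)C=C3OCC)[C@@H](O[Si](C)(C)C(C)(C)C)[C@@H]2c2cc(OC)cc(OC)c2)cc1 | intermediate (not isolated)
25 | dienylketene: 4-(cyclopentenyl)-3-ethoxybuta-1,3-dien-1-one, stereocentres as in 21 | COc1ccc([C@H]2C=C(C=C(OCC)C=C=O)[C@@H](O[Si](C)(C)C(C)(C)C)[C@@H]2c2cc(OC)cc(OC)c2)cc1 | intermediate (not isolated)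
26 | cyclohexa-2,4-dienone tautomer of 27 (7a-H, C7 ketone), C1 to C3 as in 27 | COc1ccc([C@H]2C3C(=O)C=C(OCC)C=C3[C@@H](O[Si](C)(C)C(C)(C)C)[C@@H]2c2cc(OC)cc(OC)c2)cc1 | intermediate (not isolated)
27 | (1S,2S,3S)-3-[(tert-butyldimethylsilyl)oxy]-2-(3,5-dimethoxyphenyl)-5-ethoxy-1-(4-methoxyphenyl)indan-7-ol | COc1ccc([C@H]2c3c(O)cc(OCC)cc3[C@@H](O[Si](C)(C)C(C)(C)C)[C@@H]2c2cc(OC)cc(OC)c2)cc1 | intermediate (key-step product)
28 | tert-butyl{[(1S,2S,3S)-2-(3,5-dimethoxyphenyl)-5-ethoxy-7-methoxy-1-(4-methoxyphenyl)indan-3-yl]oxy}dimethylsilane | COc1ccc([C@H]2c3c(OC)cc(OCC)cc3[C@@H](O[Si](C)(C)C(C)(C)C)[C@@H]2c2cc(OC)cc(OC)c2)cc1 | intermediate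
29 | (1S,2S,3S)-2-(3,5-dimethoxyphenyl)-5-ethoxy-7-methoxy-1-(4-methoxyphenyl)indan-3-ol | COc1ccc([C@H]2c3c(OC)cc(OCC)cc3[C@@H](O)[C@@H]2c2cc(OC)cc(OC)c2)cc1 | intermediate
30 | S-[(1S,2S,3S)-2-(3,5-dimethoxyphenyl)-5-ethoxy-7-methoxy-1-(4-methoxyphenyl)indan-3-yl] ethanethioate (sulfur trans to the C2 aryl group expected) | COc1ccc([C@H]2c3c(OC)cc(OCC)cc3[C@@H](SC(C)=O)[C@@H]2c2cc(OC)cc(OC)c2)cc1 | intermediate
31 | 5-bromo-2-hydroxybenzonitrile | N#Cc1cc(Br)ccc1O | starting material
32 | 4-methoxybenzyl chloride | COc1ccc(CCl)cc1 | starting material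
33 | 5-bromo-2-[(4-methoxybenzyl)oxy]benzonitrile | N#Cc1cc(Br)ccc1OCc1ccc(OC)cc1 | intermediate
34 | (3,5-dimethoxyphenyl)magnesium chloride | COc1cc([Mg]Cl)cc(OC)c1 | starting material
35 | N-chloromagnesium ketimine of 36 | COc1cc(cc(OC)c1)C(=N[Mg]Cl)c1cc(Br)ccc1OCc1ccc(OC)cc1 | intermediate (not isolated)
36 | {5-bromo-2-[(4-methoxybenzyl)oxy]phenyl}(3,5-dimethoxyphenyl)methanone | COc1cc(cc(OC)c1)C(=O)c1cc(Br)ccc1OCc1ccc(OC)cc1 | intermediate
37 | hydrazone of 36 (E/Z mixture) | COc1cc(cc(OC)c1)C(=NN)c1cc(Br)ccc1OCc1ccc(OC)cc1 | intermediate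
38 | diaryldiazomethane from 37 | COc1cc(cc(OC)c1)C(=[N+]=[N-])c1cc(Br)ccc1OCc1ccc(OC)cc1 | intermediate (not isolated)
39 | (2S,3R)-5-bromo-3-(3,5-dimethoxyphenyl)-2-(4-methoxyphenyl)-2,3-dihydro-1-benzofuran (cis) | Brc1ccc2c(c1)[C@@H](c1cc(OC)cc(OC)c1)[C@@H](c1ccc(OC)cc1)O2 | intermediate
40 | (2R,3R)-5-bromo-3-(3,5-dimethoxyphenyl)-2-(4-methoxyphenyl)-2,3-dihydro-1-benzofuran (trans) | Brc1ccc2c(c1)[C@@H](c1cc(OC)cc(OC)c1)[C@H](c1ccc(OC)cc1)O2 | intermediate
41 | 5-lithio derivative of 40 | [Li]c1ccc2c(c1)[C@@H](c1cc(OC)cc(OC)c1)[C@H](c1ccc(OC)cc1)O2 | intermediate (not isolated)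
42 | (2R,3R)-3-(3,5-dimethoxyphenyl)-2-(4-methoxyphenyl)-2,3-dihydro-1-benzofuran-5-carbaldehyde | O=Cc1ccc2c(c1)[C@@H](c1cc(OC)cc(OC)c1)[C@H](c1ccc(OC)cc1)O2 | intermediate (not isolated)
43 | [(2R,3R)-3-(3,5-dimethoxyphenyl)-2-(4-methoxyphenyl)-2,3-dihydro-1-benzofuran-5-yl]methanol | OCc1ccc2c(c1)[C@@H](c1cc(OC)cc(OC)c1)[C@H](c1ccc(OC)cc1)O2 | intermediate
44 | (2R,3R)-5-(bromomethyl)-3-(3,5-dimethoxyphenyl)-2-(4-methoxyphenyl)-2,3-dihydro-1-benzofuran | BrCc1ccc2c(c1)[C@@H](c1cc(OC)cc(OC)c1)[C@H](c1ccc(OC)cc1)O2 | intermediate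
45 | sodium (1S,2S,3S)-2-(3,5-dimethoxyphenyl)-5-ethoxy-7-methoxy-1-(4-methoxyphenyl)indane-3-thiolate | COc1ccc([C@H]2c3c(OC)cc(OCC)cc3[C@@H]([S-])[C@@H]2c2cc(OC)cc(OC)c2)cc1.[Na+] | intermediate (not isolated)
46 | sulfide: (2R,3R)-dihydrobenzofuran-5-ylmethyl (1S,2S,3S)-indan-3-yl sulfide, full name as in step 19 | COc1ccc([C@H]2c3c(OC)cc(OCC)cc3[C@@H](SCc3ccc4c(c3)[C@@H](c3cc(OC)cc(OC)c3)[C@H](c3ccc(OC)cc3)O4)[C@@H]2c2cc(OC)cc(OC)c2)cc1 | intermediate
47 | sulfoxide of 46 (sulfur configuration unassigned) | COc1ccc([C@H]2c3c(OC)cc(OCC)cc3[C@@H](S(=O)Cc3ccc4c(c3)[C@@H](c3cc(OC)cc(OC)c3)[C@H](c3ccc(OC)cc3)O4)[C@@H]2c2cc(OC)cc(OC)c2)cc1 | intermediate (not isolated)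
48 | sulfone of 46, full name as in step 20 | COc1ccc([C@H]2c3c(OC)cc(OCC)cc3[C@@H](S(=O)(=O)Cc3ccc4c(c3)[C@@H](c3cc(OC)cc(OC)c3)[C@H](c3ccc(OC)cc3)O4)[C@@H]2c2cc(OC)cc(OC)c2)cc1 | intermediate
49 | α-chloro sulfone: 48 chlorinated at the exocyclic benzylic carbon (new centre unassigned) | COc1ccc([C@H]2c3c(OC)cc(OCC)cc3[C@@H](S(=O)(=O)C(Cl)c3ccc4c(c3)[C@@H](c3cc(OC)cc(OC)c3)[C@H](c3ccc(OC)cc3)O4)[C@@H]2c2cc(OC)cc(OC)c2)cc1 | intermediate (not isolated)
50 | episulfone: thiirane 1,1-dioxide spiro-fused at indane C3 and bearing the dihydrobenzofuranyl group (ring centres unassigned) | COc1ccc([C@H]2c3c(OC)cc(OCC)cc3C3(C(c4ccc5c(c4)[C@@H](c4cc(OC)cc(OC)c4)[C@H](c4ccc(OC)cc4)O5)S3(=O)=O)[C@@H]2c2cc(OC)cc(OC)c2)cc1 | intermediate (not isolated)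
51 | (2R,3R)-3-(3,5-dimethoxyphenyl)-5-{(E)-[(1S,2S)-2-(3,5-dimethoxyphenyl)-5-ethoxy-7-methoxy-1-(4-methoxyphenyl)indan-3-ylidene]methyl}-2-(4-methoxyphenyl)-2,3-dihydro-1-benzofuran | COc1ccc([C@H]2c3c(OC)cc(OCC)cc3/C(=C/c3ccc4c(c3)[C@@H](c3cc(OC)cc(OC)c3)[C@H](c3ccc(OC)cc3)O4)[C@@H]2c2cc(OC)cc(OC)c2)cc1 | intermediate
52 | octakis(dibromoboryl) ether of 53 | BrB(Br)Oc1ccc([C@H]2c3c(OB(Br)Br)cc(OB(Br)Br)cc3/C(=C/c3ccc4c(c3)[C@@H](c3cc(OB(Br)Br)cc(OB(Br)Br)c3)[C@H](c3ccc(OB(Br)Br)cc3)O4)[C@@H]2c2cc(OB(Br)Br)cc(OB(Br)Br)c2)cc1 | intermediate (not isolated)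
53 | (1S,2S,3E)-2-(3,5-dihydroxyphenyl)-3-{[(2R,3R)-3-(3,5-dihydroxyphenyl)-2-(4-hydroxyphenyl)-2,3-dihydro-1-benzofuran-5-yl]methylidene}-1-(4-hydroxyphenyl)indane-5,7-diol | Oc1ccc([C@H]2c3c(O)cc(O)cc3/C(=C/c3ccc4c(c3)[C@@H](c3cc(O)cc(O)c3)[C@H](c3ccc(O)cc3)O4)[C@@H]2c2cc(O)cc(O)c2)cc1 | target

**Step count.** Total: 22 steps. Longest linear sequence: 15 steps (steps 1–11 and 19–22); the dihydrobenzofuran branch (steps 12–18) joins at step 19.

**Steps most likely to fail, each with a fallback**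

Step 8. The vinylketene may be consumed by dimerisation, by a [1,5]-hydrogen shift from the doubly activated allylic and benzylic C–H (which would also erase the C1 centre), or by acylating the product phenol; the electron-rich aryl groups may also degrade under irradiation. The fallback makes the same ketene thermally, in the dark. Setting out from triflate 16, palladium-catalysed coupling with the Reformatsky reagent BrZnCH2CO2Et (Pd(PPh3)4, THF, 60 °C) should give ethyl 2-[(3S,4S,5S)-5-[(tert-butyldimethylsilyl)oxy]-4-(3,5-dimethoxyphenyl)-3-(4-methoxyphenyl)cyclopent-1-en-1-yl]acetate F1. LiOH in THF/water should give the corresponding acetic acid F2, and 1-chloro-N,N,2-trimethylpropenylamine in CH2Cl2 the acid chloride F3 under neutral conditions. Slow addition of Et3N to F3 and 22 in CH2Cl2 at 20 °C generates ketene 23 by dehydrochlorination and traps it as cyclobutenone 24. Heating 24 in toluene at 80–110 °C then completes the electrocyclic cascade, and the route is rejoined at 27.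

Step 21. Halogenation of the hindered sulfone may be slow, dichlorocarbene may add to the electron-rich alkene as it forms, and control of the alkene geometry may be poor. The fallback is a Julia–Kocienski olefination. It sets out from thioacetate 30 and from aldehyde 42, which is isolated by omitting the borohydride stage of step 17. Thiolate 45 (NaOMe, MeOH/THF) is arylated with 5-chloro-1-phenyl-1H-tetrazole to give 5-{[(1S,2S,3S)-2-(3,5-dimethoxyphenyl)-5-ethoxy-7-methoxy-1-(4-methoxyphenyl)indan-3-yl]sulfanyl}-1-phenyl-1H-tetrazole F4. Oxidation with H2O2 and (NH4)6Mo7O24·4H2O in EtOH gives the corresponding tetrazolyl sulfone F5. Deprotonation with KN(SiMe3)2 in THF at −78 °C and addition of 42 should deliver alkene 51, where the route is rejoined; any Z isomer would be equilibrated to the less strained E isomer with catalytic PhSSPh under visible light.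

Step 22. Acid generated during the dealkylation may move the exocyclic double bond into the five-membered ring, the dihydrofuran may open cationically and be intercepted by bromide, and cleavage of eight ethers may stop short. The fallback replaces the Lewis acid by nucleophilic dealkylation under basic conditions. Setting out from 51, NaSEt in DMF at about 130 °C attacks the methyl and ethyl carbons by SN2 and releases the phenoxides, which give 53 on acidification. No cation is formed at the dihydrofuran or at the styrene, and no new compound lies on this path.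

Further compounds
F1 | step 8 | ethyl 2-[(3S,4S,5S)-5-[(tert-butyldimethylsilyl)oxy]-4-(3,5-dimethoxyphenyl)-3-(4-methoxyphenyl)cyclopent-1-en-1-yl]acetate | COc1ccc([C@H]2C=C(CC(=O)OCC)[C@@H](O[Si](C)(C)C(C)(C)C)[C@@H]2c2cc(OC)cc(OC)c2)cc1
F2 | step 8 | 2-[(3S,4S,5S)-5-[(tert-butyldimethylsilyl)oxy]-4-(3,5-dimethoxyphenyl)-3-(4-methoxyphenyl)cyclopent-1-en-1-yl]acetic acid | COc1ccc([C@H]2C=C(CC(=O)O)[C@@H](O[Si](C)(C)C(C)(C)C)[C@@H]2c2cc(OC)cc(OC)c2)cc1
F3 | step 8 | 2-[(3S,4S,5S)-5-[(tert-butyldimethylsilyl)oxy]-4-(3,5-dimethoxyphenyl)-3-(4-methoxyphenyl)cyclopent-1-en-1-yl]acetyl chloride | COc1ccc([C@H]2C=C(CC(=O)Cl)[C@@H](O[Si](C)(C)C(C)(C)C)[C@@H]2c2cc(OC)cc(OC)c2)cc1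
F4 | step 21 | 5-{[(1S,2S,3S)-2-(3,5-dimethoxyphenyl)-5-ethoxy-7-methoxy-1-(4-methoxyphenyl)indan-3-yl]sulfanyl}-1-phenyl-1H-tetrazole | COc1ccc([C@H]2c3c(OC)cc(OCC)cc3[C@@H](Sc3nnnn3-c3ccccc3)[C@@H]2c2cc(OC)cc(OC)c2)cc1
F5 | step 21 | 5-{[(1S,2S,3S)-2-(3,5-dimethoxyphenyl)-5-ethoxy-7-methoxy-1-(4-methoxyphenyl)indan-3-yl]sulfonyl}-1-phenyl-1H-tetrazole | COc1ccc([C@H]2c3c(OC)cc(OCC)cc3[C@@H](S(=O)(=O)c3nnnn3-c3ccccc3)[C@@H]2c2cc(OC)cc(OC)c2)cc1
F0 | step 22 | none | none
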